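The constants used here are made up; no experiment stands behind them.

Count first. Then read the flasks and what is asked of them.

common to all: starting material 0.21 M; protic impurity 0.0630 M; time 12 h
- autumn: temperature 80 °C
- summer: temperature 110 °C
- dawn: temperature 140 °C

* the best flask by amount of target, in percent of the starting material charged; "all alike" if 1.5 percentage points covers them all (autumn / summer / dawn / all alike)
* amount of target at the end, in percent of the starting material charged, autumn
* amount of target at the end, in percent of the starting material charged, summer
* amount of target at the end, in percent of the starting material charged, dawn

- a species is counted by the starting material in it: one side product counts as two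
- at 80 °C the constants are as listed, elsewhere as the activation energies and enthalpies make them
- in a conversion other conformer counts as not yet reacted

    starting material + target → side product (k1 = 2.47 L mol⁻¹ h⁻¹, Ea1 = 91.0 kJ mol⁻¹)
    starting material → target (k2 = 0.295 h⁻¹, Ea2 = 113 kJ mol⁻¹)
    target → over-reaction product (k3 = 2.03 × 10⁻⁴ h⁻¹, Ea3 = 124 kJ mol⁻¹)
    other conformer → isomer of the product (k4 = 0.104 h⁻¹, Ea4 = 119 kJ mol⁻¹)
    starting material ⇌ other conformer (K5 = 0.969, k5 = 0.109 h⁻¹, Ea5 = 115 kJ mol⁻¹, ΔH5 = 8.00 kJ mol⁻¹)
    other conformer + protic impurity → quenched substrate (k6 = 0.695 L mol⁻¹ h⁻¹, Ea6 = 92.0 kJ mol⁻¹)
    (constants at 80 °C)

For whoever takes the bench: each flask holds starting material, which turns into target by itself, or meets target to give side product, or slips reversibly into the other conformer. That conformer goes on to isomer of the product, or with protic impurity to quenched substrate. Target also goes on by itself to over-reaction product, with 2.03 × 10⁻⁴ h⁻¹ at 80 °C and 124 kJ mol⁻¹.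

So I count two things over 12 h. Making turnovers, the constant of the step to target times the time, come to 3.54 in autumn, 72.1 in summer and 947 in dawn. Loss turnovers, reckoned the same way for the over-reaction, come to 0.00244, 0.0665 and 1.12. This second number is the loss count: the over-reaction constant at the flask's temperature times the time.

Making ends early against loss, so target made in a hot flask keeps e to the minus loss count of itself: 93.6% in summer, 32.5% in dawn. When you come to those two, expect making to be long over and target to be the thing still moving.

Don't raise the bath. Warmth does help the split, because the step to target gains on the step to side product, but dawn must make 2.88 times what summer makes just to match it. My count stops at the share kept, not the amount made. I commit to summer.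

The forecast names summer, with 37.5%, 45.5% and 18.3% for autumn, summer and dawn, saying that at dawn over-reaction “destroys most of it”.

The flasks give summer as best, with 37.5%, 45.9% and 18.5% of the charge for autumn, summer and dawn.

In summer the half-life of starting material by the step to target, 0.12 h at 0.0767 h, is short against 12 h, and that step has >99.9% of its turnover behind it by 2.40 h. Target over target plus over-reaction product then stands at 93.6% in summer and 32.6% in dawn at 12.0 h, where the loss count keeps 93.6% and 32.5%. The neighbouring flask, summer kept at 125 °C, has a loss count of 0.288, which keeps 75.0%, and it ends with 40.0% target beside 13.3% over-reaction product, a share of 75.0%.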